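**Plan**

- Retrosynthesis: the ring B carboxyl is traced back to a dimethyl acetal and the ring A phenol to its benzyl ether. Ring B is then cut at C1–C2 and C5–C6 (benzoic acid numbering: C1 CO2H, C2 OH, C3 Cl, C4 CH3, C6 O-aryl) into an aryloxy alkyne and 4-chloro-3-methylcyclobutenone. The alkyne is cut at its O–C(sp) bond into the ring A phenol and a 1,1-dibromoalkene.
- Enabling feature: ring B is a phenol with a carbon substituent (C1) ortho and an ether oxygen (C6) meta to the C2 hydroxyl, with C3–Cl and C4–CH3 on the other flank. This is the pattern a vinylketene plus oxygen-substituted alkyne benzannulation lays down.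
- Forward: ring A is bought as a salicylate, gains its C5 oxygen by C–H borylation/oxidation and is joined through oxygen to the three-carbon alkyne. Ring B is the only ring formed (step 8). Acetal hydrolysis, aldehyde oxidation and debenzylation finish the route.
- Stereochemistry: the target has no stereocentre. The racemic centre of the cyclobutenone and all alkene geometries are erased on aromatisation.

Key step: step 8

Remark: commercial 2,2-dimethoxyacetaldehyde (an aqueous solution) is assumed to be extracted into CH2Cl2 and dried before step 5. Propyne is used as the condensed gas.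

**Route**

Step 1
Reactants: 1 propyne; 2 trichloroacetyl chloride
Product: 4 4,4-dichloro-3-methylcyclobut-2-en-1-one, via dichloroketene 3 (not isolated)
Conditions: Zn(Cu) couple, Et2O/DME, excess propyne (dry-ice condenser), 0 °C to rt; crude 4 used at once
Reagents that add atoms: none
Why: Zinc removes two chlorines from 2 to give dichloroketene, whose thermal [2+2] ketene–alkyne cycloaddition joins the ketene carbonyl carbon to the unsubstituted alkyne carbon, so the methyl group should end up at C3 next to the CCl2 carbon.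

Step 2
Reactants: 4 4,4-dichloro-3-methylcyclobut-2-en-1-one
Product: 5 4-chloro-3-methylcyclobut-2-en-1-one (racemic)
Conditions: Zn dust (1.1 equiv), AcOH, TMEDA, EtOH, −10 to 0 °C; kept as a toluene solution
Reagents that add atoms: none
Why: Zinc/acetic acid reduction of an α,α-dichloroketone takes the first chlorine much faster than the second, and the amine-buffered medium with one equivalent of metal should hold back over-reduction and allylic transposition, leaving chlorine on the sp3 carbon (new centre racemic, erased later).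

Step 3
Reactants: 6 methyl 2-hydroxy-3-methoxybenzoate
Product: 8 methyl 2,5-dihydroxy-3-methoxybenzoate, via aryl boronate 7 (not isolated)
Conditions: [Ir(OMe)(cod)]2 (1.5 mol%), 4,4'-di-tert-butyl-2,2'-bipyridine (3 mol%), B2pin2 (1.5 equiv), THF, 80 °C; then aq. KHSO5 (as the triple salt 2KHSO5·KHSO4·K2SO4), acetone, rt; Na2S2O4 wash
Reagents that add atoms: potassium peroxymonosulfate, [K+].[O-]S(=O)(=O)OO (the new oxygen); bis(pinacolato)diboron, CC1(C)OB(OC1(C)C)B1OC(C)(C)C(C)(C)O1 (boryl group of 7 only)
Why: Iridium-catalysed aromatic C–H borylation is sterically governed and should take C5, the only ring C–H without an ortho substituent, and one-pot peroxymonosulfate oxidation of the boronate gives the phenol (any O–B bond at the free phenol hydrolyses in the work-up; dithionite returns any quinone).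

Step 4
Reactants: 8 methyl 2,5-dihydroxy-3-methoxybenzoate
Product: 9 methyl 5-(benzyloxy)-2-hydroxy-3-methoxybenzoate
Conditions: BnBr (1.05 equiv), K2CO3 (1.1 equiv), acetone, reflux, N2
Reagents that add atoms: benzyl bromide, BrCc1ccccc1
Why: Williamson etherification should be selective for the 5-hydroxyl because the 2-hydroxyl is hydrogen-bonded to the ester and flanked by two ortho substituents.

Step 5
Reactants: 10 2,2-dimethoxyacetaldehyde
Product: 11 1,1-dibromo-3,3-dimethoxyprop-1-ene
Conditions: CBr4, PPh3, Et3N, CH2Cl2, 0 °C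
Reagents that add atoms: carbon tetrabromide, BrC(Br)(Br)Br
Why: Ramirez (Corey–Fuchs first stage) dibromo-olefination of an aldehyde, with Et3N buffering the medium so the acetal survives.

Step 6
Reactants: 9 methyl 5-(benzyloxy)-2-hydroxy-3-methoxybenzoate; 11 1,1-dibromo-3,3-dimethoxyprop-1-ene
Product: 12 methyl 5-(benzyloxy)-2-{[(1Z)-1-bromo-3,3-dimethoxyprop-1-en-1-yl]oxy}-3-methoxybenzoate
Conditions: CuI (10 mol%), 2,2'-bipyridine (20 mol%), K3PO4, 11 (1.5 equiv), toluene, 110 °C
Reagents that add atoms: none
Why: Ullmann-type copper-catalysed C–O coupling of a phenol with a 1,1-dibromoalkene, in which the bromine trans to the substituent reacts first to give the (Z)-bromoenol ether, and excess 11 limits a second substitution.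

Step 7
Reactants: 12 the (Z)-bromoenol ether
Product: 13 methyl 5-(benzyloxy)-2-[(3,3-dimethoxyprop-1-yn-1-yl)oxy]-3-methoxybenzoate
Conditions: KN(SiMe3)2 (1.3 equiv), THF, −78 to −30 °C; pH 7 buffer quench; Et3N-deactivated silica
Reagents that add atoms: none
Why: Anti E2 dehydrobromination of a bromoenol ether to the ynol ether, with a non-nucleophilic amide base chosen over an alkoxide to spare the methyl ester.

Step 8
Reactants: 5 4-chloro-3-methylcyclobut-2-en-1-one; 13 the aryloxy alkyne
Product: 18 methyl 5-(benzyloxy)-2-[4-chloro-2-(dimethoxymethyl)-3-hydroxy-5-methylphenoxy]-3-methoxybenzoate, via vinylketene 14 (not isolated), via vinylcyclobutenone 15 (not isolated), via dienylketene 16 (not isolated), via cyclohexadienone 17 (not isolated)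
Conditions: 13 in toluene, 90 °C, 5 (1.3 equiv) added over 3 h; then 110 °C
Reagents that add atoms: none
Why: Above about 80 °C cyclobutenone 5 opens by four-electron electrocyclic cleavage (chlorine turning outward) to chlorovinylketene 14, which adds [2+2] across the electron-rich triple bond of 13, the ketene carbonyl carbon bonding to the alkyne carbon remote from oxygen, to give 4-vinylcyclobutenone 15. Reversible four-electron opening of 15 gives dienylketene 16, and ring B closes by a thermally allowed disrotatory six-electron electrocyclisation (C2–C3 bond) to cyclohexadienone 17, which tautomerises to phenol 18. The closest known reaction is the Danheiser benzannulation of cyclobutenones with alkoxy- and siloxyalkynes, of which an aryloxyalkyne is a somewhat less nucleophilic member. No stereocentre survives, since the sp3 centres of 5, 15 and 17 are racemic and vanish on aromatisation. Only regiocontrol is needed: the ynol ether polarity places the aryloxy carbon (C6) next to the former cyclobutenone CH (C5) and the acetal carbon (C1) next to the carbonyl-derived C2, while chlorine, on the sp3 carbon of 5, becomes the ketene-remote terminus and lands at C3 beside the new hydroxyl. Slow addition of 5 keeps the ketene concentration low against dimerisation and against acylation of the hindered product phenol.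

Step 9
Reactants: 18 the acetal phenol
Product: 19 methyl 5-(benzyloxy)-2-(4-chloro-2-formyl-3-hydroxy-5-methylphenoxy)-3-methoxybenzoate
Conditions: 1 M aq. HCl, THF, 0 °C to rt
Reagents that add atoms: water, O
Why: Acid-catalysed hydrolysis of a dimethyl acetal, assisted by the ortho hydroxyl, should give the hydrogen-bonded salicylaldehyde while the ester and benzyl ether are untouched.

Step 10
Reactants: 19 the salicylaldehyde
Product: 20 6-[4-(benzyloxy)-2-methoxy-6-(methoxycarbonyl)phenoxy]-3-chloro-2-hydroxy-4-methylbenzoic acid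
Conditions: NaClO2, NaH2PO4, 2-methyl-2-butene (excess), t-BuOH/THF/H2O, 0 °C to rt
Reagents that add atoms: sodium chlorite, [Na+].[O-]Cl=O
Why: Pinnick oxidation takes the aldehyde to the acid, and the alkene scavenger removes hypochlorous acid so that neither electron-rich ring should be chlorinated.

Step 11
Reactants: 20 the benzyl-protected acid
Product: 21 3-chloro-2-hydroxy-6-[4-hydroxy-2-methoxy-6-(methoxycarbonyl)phenoxy]-4-methylbenzoic acid (isodihydromaldoxin)
Conditions: BCl3 (5 equiv), pentamethylbenzene (3 equiv), CH2Cl2, −78 °C; then H2O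
Reagents that add atoms: none
Why: Lewis-acid cleavage of the aryl benzyl ether with a cation scavenger avoids hydrogenolysis (which would endanger the aryl chloride) and at −78 °C should spare the methyl ether and methyl ester.

**Compound list**

1 | propyne | CC#C | starting material
2 | trichloroacetyl chloride | ClC(=O)C(Cl)(Cl)Cl | starting material
3 | dichloroketene | ClC(Cl)=C=O | intermediate
4 | 4,4-dichloro-3-methylcyclobut-2-en-1-one | CC1=CC(=O)C1(Cl)Cl | intermediate
5 | 4-chloro-3-methylcyclobut-2-en-1-one (racemic) | CC1=CC(=O)C1Cl | intermediate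
6 | methyl 2-hydroxy-3-methoxybenzoate | COC(=O)c1cccc(OC)c1O | starting material
7 | methyl 2-hydroxy-3-methoxy-5-(4,4,5,5-tetramethyl-1,3,2-dioxaborolan-2-yl)benzoate | COC(=O)c1cc(B2OC(C)(C)C(C)(C)O2)cc(OC)c1O | intermediate
8 | methyl 2,5-dihydroxy-3-methoxybenzoate | COC(=O)c1cc(O)cc(OC)c1O | intermediate
9 | methyl 5-(benzyloxy)-2-hydroxy-3-methoxybenzoate | COC(=O)c1cc(OCc2ccccc2)cc(OC)c1O | intermediate
10 | 2,2-dimethoxyacetaldehyde | COC(OC)C=O | starting material
11 | 1,1-dibromo-3,3-dimethoxyprop-1-ene | COC(OC)C=C(Br)Br | intermediate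
12 | methyl 5-(benzyloxy)-2-{[(1Z)-1-bromo-3,3-dimethoxyprop-1-en-1-yl]oxy}-3-methoxybenzoate | COC(=O)c1cc(OCc2ccccc2)cc(OC)c1O/C(Br)=C/C(OC)OC | intermediate
13 | methyl 5-(benzyloxy)-2-[(3,3-dimethoxyprop-1-yn-1-yl)oxy]-3-methoxybenzoate | COC(=O)c1cc(OCc2ccccc2)cc(OC)c1OC#CC(OC)OC | intermediate
14 | (3E)-4-chloro-3-methylbuta-1,3-dien-1-one | O=C=C/C(C)=C/Cl | intermediate
15 | methyl 5-(benzyloxy)-2-({4-[(1E)-1-chloroprop-1-en-2-yl]-2-(dimethoxymethyl)-3-oxocyclobut-1-en-1-yl}oxy)-3-methoxybenzoate (racemic) | COC(=O)c1cc(OCc2ccccc2)cc(OC)c1OC1=C(C(OC)OC)C(=O)C1/C(C)=C/Cl | intermediate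
16 | methyl 5-(benzyloxy)-2-{[(3E,5E)-6-chloro-2-(dimethoxymethyl)-5-methyl-1-oxohexa-1,3,5-trien-3-yl]oxy}-3-methoxybenzoate | Cl/C=C(C)/C=C(Oc1c(OC)cc(OCc2ccccc2)cc1C(=O)OC)\C(C(OC)OC)=C=O | intermediate
17 | methyl 5-(benzyloxy)-2-{[4-chloro-2-(dimethoxymethyl)-5-methyl-3-oxocyclohexa-1,5-dien-1-yl]oxy}-3-methoxybenzoate (racemic) | COC(=O)c1cc(OCc2ccccc2)cc(OC)c1OC1=C(C(OC)OC)C(=O)C(Cl)C(C)=C1 | intermediate
18 | methyl 5-(benzyloxy)-2-[4-chloro-2-(dimethoxymethyl)-3-hydroxy-5-methylphenoxy]-3-methoxybenzoate | COC(=O)c1cc(OCc2ccccc2)cc(OC)c1Oc1cc(C)c(Cl)c(O)c1C(OC)OC | intermediate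
19 | methyl 5-(benzyloxy)-2-(4-chloro-2-formyl-3-hydroxy-5-methylphenoxy)-3-methoxybenzoate | COC(=O)c1cc(OCc2ccccc2)cc(OC)c1Oc1cc(C)c(Cl)c(O)c1C=O | intermediate
20 | 6-[4-(benzyloxy)-2-methoxy-6-(methoxycarbonyl)phenoxy]-3-chloro-2-hydroxy-4-methylbenzoic acid | COC(=O)c1cc(OCc2ccccc2)cc(OC)c1Oc1cc(C)c(Cl)c(O)c1C(=O)O | intermediate
21 | 3-chloro-2-hydroxy-6-[4-hydroxy-2-methoxy-6-(methoxycarbonyl)phenoxy]-4-methylbenzoic acid (isodihydromaldoxin) | COC(=O)c1cc(O)cc(OC)c1Oc1cc(C)c(Cl)c(O)c1C(=O)O | target

**Count and risks**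

Total steps: 11. Longest linear sequence: 8 steps (6 → 21 through steps 3, 4, 6, 7, 8, 9, 10, 11).

Steps most likely to fail:

1. Step 8. Capture of the vinylketene by the aryloxy alkyne may be slower than ketene self-condensation, and traces of HCl from the chlorocyclobutenone may ionise the propargylic acetal before the cycloaddition. The fallback lowers the masked carboxyl to a silyl-protected hydroxymethyl group, which makes the alkyne more electron-rich and acid-tolerant. It sets out from phenol 9 and comes back at aldehyde 19.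
   - Ramirez olefination of (tert-butyldimethylsilyloxy)acetaldehyde gives tert-butyl[(3,3-dibromoprop-2-en-1-yl)oxy]dimethylsilane F1.
   - CuI/2,2'-bipyridine/K3PO4 coupling of F1 with 9 gives methyl 5-(benzyloxy)-2-{[(1Z)-1-bromo-3-{[tert-butyl(dimethyl)silyl]oxy}prop-1-en-1-yl]oxy}-3-methoxybenzoate F2.
   - KN(SiMe3)2 converts F2 into methyl 5-(benzyloxy)-2-[(3-{[tert-butyl(dimethyl)silyl]oxy}prop-1-yn-1-yl)oxy]-3-methoxybenzoate F3.
   - Heating F3 with 5 in toluene, as in step 8, should give methyl 5-(benzyloxy)-2-[2-({[tert-butyl(dimethyl)silyl]oxy}methyl)-4-chloro-3-hydroxy-5-methylphenoxy]-3-methoxybenzoate F4.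
   - HF·pyridine removes the silyl group to give methyl 5-(benzyloxy)-2-[4-chloro-3-hydroxy-2-(hydroxymethyl)-5-methylphenoxy]-3-methoxybenzoate F5, and MnO2 oxidation of this benzylic alcohol gives 19.

2. Step 2. Reduction may run on to the chlorine-free cyclobutenone, or the allyl-type zinc intermediate may be protonated at its far terminus so that chlorine moves onto the double bond; the latter would put chlorine at C5 after the annulation. The fallback generates the same vinylketene 14 without a cyclobutenone, by photochemical Wolff rearrangement. It sets out from alkyne 13 and comes back at 18.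
   - The known (2E)-3-chloro-2-methylprop-2-enoic acid is converted with oxalyl chloride into (2E)-3-chloro-2-methylprop-2-enoyl chloride F6.
   - Acylation of diazomethane with F6 in the presence of Et3N (first stage of an Arndt–Eistert sequence) gives (3E)-4-chloro-1-diazo-3-methylbut-3-en-2-one F7.
   - Irradiation of F7 with 13 (300 nm, 1,2-dichloroethane, rt, then 80 °C) should give 14 by vinyl migration, which passes through 15, 16 and 17 to 18.

3. Step 6. The doubly ortho-substituted, chelating phenoxide of 9 may fail to displace bromide at copper, or a second phenol may add to give the ketene acetal. The fallback forms the C–O bond by SN2 alkylation and unveils the triple bond by enol triflate elimination. It sets out from phenol 9 and comes back at alkyne 13.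
   - K2CO3/acetone alkylation of 9 with 3-bromo-1,1-dimethoxypropan-2-one gives methyl 5-(benzyloxy)-2-(3,3-dimethoxy-2-oxopropoxy)-3-methoxybenzoate F8.
   - KN(SiMe3)2 is added at −78 °C to F8 premixed with N-(5-chloro-2-pyridyl)triflimide, giving methyl 5-(benzyloxy)-2-{[(1Z)-3,3-dimethoxy-2-{[(trifluoromethyl)sulfonyl]oxy}prop-1-en-1-yl]oxy}-3-methoxybenzoate F9. The in-situ trapping is meant to outpace attack of the enolate on the neighbouring ester.
   - A second equivalent of KN(SiMe3)2 eliminates triflate anti to the vinyl hydrogen and gives 13.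

**Further compounds**

F1 | step 8 | tert-butyl[(3,3-dibromoprop-2-en-1-yl)oxy]dimethylsilane | CC(C)(C)[Si](C)(C)OCC=C(Br)Br
F2 | step 8 | methyl 5-(benzyloxy)-2-{[(1Z)-1-bromo-3-{[tert-butyl(dimethyl)silyl]oxy}prop-1-en-1-yl]oxy}-3-methoxybenzoate | COC(=O)c1cc(OCc2ccccc2)cc(OC)c1O/C(Br)=C/CO[Si](C)(C)C(C)(C)C
F3 | step 8 | methyl 5-(benzyloxy)-2-[(3-{[tert-butyl(dimethyl)silyl]oxy}prop-1-yn-1-yl)oxy]-3-methoxybenzoate | COC(=O)c1cc(OCc2ccccc2)cc(OC)c1OC#CCO[Si](C)(C)C(C)(C)C
F4 | step 8 | methyl 5-(benzyloxy)-2-[2-({[tert-butyl(dimethyl)silyl]oxy}methyl)-4-chloro-3-hydroxy-5-methylphenoxy]-3-methoxybenzoate | COC(=O)c1cc(OCc2ccccc2)cc(OC)c1Oc1cc(C)c(Cl)c(O)c1CO[Si](C)(C)C(C)(C)C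
F5 | step 8 | methyl 5-(benzyloxy)-2-[4-chloro-3-hydroxy-2-(hydroxymethyl)-5-methylphenoxy]-3-methoxybenzoate | COC(=O)c1cc(OCc2ccccc2)cc(OC)c1Oc1cc(C)c(Cl)c(O)c1CO
F6 | step 2 | (2E)-3-chloro-2-methylprop-2-enoyl chloride | C/C(=C\Cl)C(Cl)=O
F7 | step 2 | (3E)-4-chloro-1-diazo-3-methylbut-3-en-2-one | C/C(=C\Cl)C(=O)C=[N+]=[N-]
F8 | step 6 | methyl 5-(benzyloxy)-2-(3,3-dimethoxy-2-oxopropoxy)-3-methoxybenzoate | COC(=O)c1cc(OCc2ccccc2)cc(OC)c1OCC(=O)C(OC)OC
F9 | step 6 | methyl 5-(benzyloxy)-2-{[(1Z)-3,3-dimethoxy-2-{[(trifluoromethyl)sulfonyl]oxy}prop-1-en-1-yl]oxy}-3-methoxybenzoate | COC(=O)c1cc(OCc2ccccc2)cc(OC)c1O/C=C(\OS(=O)(=O)C(F)(F)F)C(OC)OC
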